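**Retrosynthetic overview**
- Last disconnection: the CH2 bridge. The ring methyl of an (R)-configured acetyl-geranyl-dimethyl cyclohexadienone is the latent bridge carbon (dehydrogenated to an o-quinone methide), and C8–H of the chromene is the nucleophile.
- The quaternary stereocentre comes from a desymmetrising asymmetric Tsuji–Trost geranylation that dearomatises symmetric 3,5-dimethylphloroacetophenone.
- The 2H-pyran ring is made in one operation by a decarboxylative formal [4+2] annulation of a 2-aryloxy-2-methylpropanoic redox-active ester with ethyl vinyl ether. C2–C3 and C4–C4a form together; the activating carboxyl leaves as CO2 and the ethoxy group as ethanol.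
- Enabling feature: O1 sits on arene carbon C8a para to the butanoyl group, between two equivalent electron-rich ring CH carbons (future C4a and C8), and C2 is an acetone-level gem-dimethyl carbon already on O1. O1=C2(+)/C8a=C4a is therefore a latent 2-oxonia-diene that accepts a two-carbon unit.
- Ring order: chromene benzene ring (bought) → pyran ring (step 5); second benzene ring (bought) → cyclohexadienone ring by dearomatisation (step 8); union (step 9).

Key step: step 5

Assumption: the enantiomer of the bisphosphine ligand that gives the (R) quaternary centre in step 8 is fixed in a first screen; the dearomatised ring is drawn in the enol tautomer of the target SMILES and the CIP descriptors refer to that drawing.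

**Step 1**
Reactants: 1 phloroglucinol (benzene-1,3,5-triol)
Product: 2 1-(2,4,6-trihydroxyphenyl)butan-1-one
Conditions: butanoyl chloride (1.05 equiv), AlCl3 (3.5 equiv), nitrobenzene/CH2Cl2, 0 to 40 °C; aqueous HCl work-up
Reagents that add atoms: butanoyl chloride, CCCC(Cl)=O
Why: Friedel–Crafts acylation of the electron-rich triol should stop after one acyl group because the chelated ketone deactivates the ring.

**Step 2**
Reactants: 2 1-(2,4,6-trihydroxyphenyl)butan-1-one
Product: 3 ethyl 2-(4-butanoyl-3,5-dihydroxyphenoxy)-2-methylpropanoate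
Conditions: ethyl 2-bromo-2-methylpropanoate (1.2 equiv), K2CO3 (1.2 equiv), DMF, 70 °C
Reagents that add atoms: ethyl 2-bromo-2-methylpropanoate, CCOC(=O)C(C)(C)Br
Why: Williamson etherification as in fibrate syntheses; the 4-hydroxyl is the only one not hydrogen-bonded to the ketone and the most acidic, so its phenoxide should be alkylated selectively, which fixes the future O1 para to the butanoyl group.

**Step 3**
Reactants: 3 ethyl 2-(4-butanoyl-3,5-dihydroxyphenoxy)-2-methylpropanoate
Product: 4 2-(4-butanoyl-3,5-dihydroxyphenoxy)-2-methylpropanoic acid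
Conditions: LiOH (4 equiv), THF/H2O, 40 °C, under N2; then 1 M HCl to pH 2
Reagents that add atoms: lithium hydroxide, [Li+].[OH-]
Why: Ester saponification; the aryl ketone and the tertiary aryl ether are inert to hydroxide, and air is excluded to protect the phenoxide.

**Step 4**
Reactants: 4 2-(4-butanoyl-3,5-dihydroxyphenoxy)-2-methylpropanoic acid
Product: 5 1,3-dioxoisoindolin-2-yl 2-(4-butanoyl-3,5-dihydroxyphenoxy)-2-methylpropanoate
Conditions: N-hydroxyphthalimide (1.1 equiv), N,N'-diisopropylcarbodiimide (1.1 equiv), DMAP (5 mol%), CH2Cl2, 0 to 25 °C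
Reagents that add atoms: N-hydroxyphthalimide, ON1C(=O)c2ccccc2C1=O
Why: Carbodiimide (Steglich-type) esterification; the α-effect nucleophile N-hydroxyphthalimide should outcompete the two chelated, ketone-deactivated phenols.

**Step 5**
Reactants: 5 1,3-dioxoisoindolin-2-yl 2-(4-butanoyl-3,5-dihydroxyphenoxy)-2-methylpropanoate
Product: 8 1-(5,7-dihydroxy-2,2-dimethyl-2H-chromen-6-yl)butan-1-one, via O-aryl oxocarbenium ion 6 (not isolated), via 4-ethoxychroman 7 (not isolated)
Conditions: ethyl vinyl ether (5 equiv), Ir(ppy)3 (1 mol%), MeCN (0.05 M), blue LEDs (450 nm), 25 °C, under N2; then evaporate volatiles, PPTS (10 mol%), toluene, 60 °C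
Reagents that add atoms: ethyl vinyl ether, C=COCC
Why: Proposed new method: photoexcited Ir(ppy)3 should transfer an electron to the N-(acyloxy)phthalimide, which fragments to CO2, phthalimide anion and the tertiary α-aryloxy radical, and tetravalent iridium oxidises this electron-rich radical to the O-aryl oxocarbenium ion 6 (radical–polar crossover), whose cationic C2 is attacked by the terminal carbon of ethyl vinyl ether (C2–C3 bond) to give an ethoxycarbenium ion at C4 that the neighbouring arene carbon captures (C4–C4a bond), giving 7, from which PPTS expels ethanol through the phenol-stabilised benzylic cation to leave the C3=C4 double bond. The closest known reaction types are the formal [4+2] (oxa-Povarov) annulation of aldehyde-derived O-aryl oxocarbenium ions with alkenes to chromans, the photoredox decarboxylative generation of carbocations from redox-active esters, and the acid-induced loss of ROH from 4-alkoxychromans; new are the decarboxylative access to a ketone-derived O-aryl cation and the enol ether as an acetylene equivalent. The pyran ring (O1–C2–C3–C4–C4a–C8a) closes stepwise by an intramolecular Friedel–Crafts (Prins-type) 6-exo-trig attack of the arene on the C4 oxocarbenium carbon, not by a concerted cycloaddition. No stereocentre has to be controlled: C2 is gem-dimethyl, and the C4 centre of 7 forms racemic and is erased by the elimination. The step needs C–C capture of 6 to outrun proton loss or return of phthalimide anion, and ring closure to outrun oligomerisation of the enol ether; the first is served by excess enol ether under non-nucleophilic redox-neutral conditions, the second by the six-membered transition state onto a ring carbon flanked by two oxygen-bearing carbons. Regiochemistry is not an issue because the 4-acyl-3,5-dihydroxyphenoxy ring is symmetric (both ortho carbons equivalent) and the para relation of O1 to the butanoyl group was fixed in step 2.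

**Step 6**
Reactants: 9 1-(2,4,6-trihydroxyphenyl)ethan-1-one
Product: 10 1-(2,4,6-trihydroxy-3,5-dimethylphenyl)ethan-1-one
Conditions: MeI (2.1 equiv), NaOMe (2.2 equiv), MeOH, 0 to 25 °C; dilute HCl work-up, chromatography
Reagents that add atoms: iodomethane, CI
Why: Base-mediated C-methylation of the phloroglucinol phenoxide at its two equivalent free ring carbons, a known route to C-methylated acylphloroglucinols; 10 should be separable from mono- and gem-dimethylated by-products.

**Step 7**
Reactants: 11 geraniol, (2E)-3,7-dimethylocta-2,6-dien-1-ol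
Product: 12 methyl (2E)-3,7-dimethylocta-2,6-dien-1-yl carbonate
Conditions: methyl chloroformate (1.2 equiv), pyridine (1.5 equiv), CH2Cl2, 0 °C
Reagents that add atoms: methyl chloroformate, COC(Cl)=O
Why: O-acylation of the primary allylic alcohol, which leaves the (E) double bond untouched.

**Step 8**
Reactants: 10 1-(2,4,6-trihydroxy-3,5-dimethylphenyl)ethan-1-one; 12 methyl (2E)-3,7-dimethylocta-2,6-dien-1-yl carbonate
Product: 13 (4R)-2-acetyl-4-[(2E)-3,7-dimethylocta-2,6-dien-1-yl]-3,5-dihydroxy-4,6-dimethylcyclohexa-2,5-dien-1-one
Conditions: Pd2(dba)3·CHCl3 (2.5 mol%), trans-N,N'-bis[2-(diphenylphosphino)benzoyl]cyclohexane-1,2-diamine (7.5 mol%, the enantiomer that furnishes 4R), 12 (1.0 equiv), THF, 0 to 25 °C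
Reagents that add atoms: none
Why: Tsuji–Trost asymmetric allylic alkylation used as a desymmetrising dearomatisation: the two methyl-bearing ring carbons of 10 are homotopic and the only C-alkylatable sites, the chiral bisphosphine pocket around the π-geranyl complex of divalent palladium selects the face of attack and so sets the (R) quaternary centre, and attack at the unhindered allyl terminus should give the linear (E)-geranyl group.

**Step 9**
Reactants: 13 (4R)-2-acetyl-4-[(2E)-3,7-dimethylocta-2,6-dien-1-yl]-3,5-dihydroxy-4,6-dimethylcyclohexa-2,5-dien-1-one; 8 1-(5,7-dihydroxy-2,2-dimethyl-2H-chromen-6-yl)butan-1-one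
Product: 15 (4R)-2-acetyl-6-[(6-butanoyl-5,7-dihydroxy-2,2-dimethyl-2H-chromen-8-yl)methyl]-4-[(2E)-3,7-dimethylocta-2,6-dien-1-yl]-3,5-dihydroxy-4-methylcyclohexa-2,5-dien-1-one, via o-quinone methide 14 (not isolated)
Conditions: Ag2O (1.2 equiv), TEMPO (0.2 equiv), 8 (1.2 equiv), THF, 0 to 25 °C, in the dark
Reagents that add atoms: none
Why: Oxidative dehydrogenation of the ring methyl between the two enol carbons (known for methylated dearomatised acylphloroglucinols) should give o-quinone methide 14, and Michael (Friedel–Crafts-type) addition of the only free arene carbon of 8, C8, then forms the methylene bridge; the quaternary centre is not involved and has no pathway to epimerise.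

**Compound list**
1 | phloroglucinol (benzene-1,3,5-triol) | Oc1cc(O)cc(O)c1 | starting material
2 | 1-(2,4,6-trihydroxyphenyl)butan-1-one | CCCC(=O)c1c(O)cc(O)cc1O | intermediate
3 | ethyl 2-(4-butanoyl-3,5-dihydroxyphenoxy)-2-methylpropanoate | CCCC(=O)c1c(O)cc(OC(C)(C)C(=O)OCC)cc1O | intermediate
4 | 2-(4-butanoyl-3,5-dihydroxyphenoxy)-2-methylpropanoic acid | CCCC(=O)c1c(O)cc(OC(C)(C)C(=O)O)cc1O | intermediate
5 | 1,3-dioxoisoindolin-2-yl 2-(4-butanoyl-3,5-dihydroxyphenoxy)-2-methylpropanoate | CCCC(=O)c1c(O)cc(OC(C)(C)C(=O)ON2C(=O)c3ccccc3C2=O)cc1O | intermediate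
6 | 2-(4-butanoyl-3,5-dihydroxyphenoxy)propan-2-ylium (O-aryl oxocarbenium ion, not isolated) | CCCC(=O)c1c(O)cc([O+]=C(C)C)cc1O | intermediate
7 | 1-(4-ethoxy-5,7-dihydroxy-2,2-dimethyl-3,4-dihydro-2H-chromen-6-yl)butan-1-one (racemic at C4, not isolated) | CCCC(=O)c1c(O)cc2OC(C)(C)CC(OCC)c2c1O | intermediate
8 | 1-(5,7-dihydroxy-2,2-dimethyl-2H-chromen-6-yl)butan-1-one | CCCC(=O)c1c(O)cc2OC(C)(C)C=Cc2c1O | intermediate
9 | 1-(2,4,6-trihydroxyphenyl)ethan-1-one | CC(=O)c1c(O)cc(O)cc1O | starting material
10 | 1-(2,4,6-trihydroxy-3,5-dimethylphenyl)ethan-1-one | CC(=O)c1c(O)c(C)c(O)c(C)c1O | intermediate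
11 | geraniol, (2E)-3,7-dimethylocta-2,6-dien-1-ol | OC/C=C(\C)CCC=C(C)C | starting material
12 | methyl (2E)-3,7-dimethylocta-2,6-dien-1-yl carbonate | COC(=O)OC/C=C(\C)CCC=C(C)C | intermediate
13 | (4R)-2-acetyl-4-[(2E)-3,7-dimethylocta-2,6-dien-1-yl]-3,5-dihydroxy-4,6-dimethylcyclohexa-2,5-dien-1-one | CC1=C(O)[C@@](C)(C/C=C(\C)CCC=C(C)C)C(O)=C(C(C)=O)C1=O | intermediate
14 | (6S)-4-acetyl-6-[(2E)-3,7-dimethylocta-2,6-dien-1-yl]-5-hydroxy-6-methyl-2-methylidenecyclohex-4-ene-1,3-dione (o-quinone methide, not isolated; same spatial arrangement as 13, the descriptor changes with the ring priorities) | C=C1C(=O)[C@@](C)(C/C=C(\C)CCC=C(C)C)C(O)=C(C(C)=O)C1=O | intermediate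
15 | (4R)-2-acetyl-6-[(6-butanoyl-5,7-dihydroxy-2,2-dimethyl-2H-chromen-8-yl)methyl]-4-[(2E)-3,7-dimethylocta-2,6-dien-1-yl]-3,5-dihydroxy-4-methylcyclohexa-2,5-dien-1-one | CCCC(=O)c1c(O)c2c(c(CC3=C(O)[C@@](C)(C/C=C(\C)CCC=C(C)C)C(O)=C(C(C)=O)C3=O)c1O)OC(C)(C)C=C2 | target

**Totals**
Total step count: 9. Longest linear sequence: 6 steps (steps 1 to 5, then step 9).

**Steps most likely to fail**

Step 5 (proposed new method). Risks are proton loss from the oxocarbenium ion or its capture by phthalimide anion before C–C bond formation, and cationic oligomerisation of the enol ether competing with ring closure. The fallback uses known chemistry, sets out from 2 and comes back at 8. Compound 2 would be O-alkylated at the 4-hydroxyl with 3-chloro-3-methylbut-1-yne (K2CO3, KI cat., CuI cat., acetone, 60 °C) to give the aryl 1,1-dimethylpropargyl ether 1-{2,6-dihydroxy-4-[(2-methylbut-3-yn-2-yl)oxy]phenyl}butan-1-one F1. Heating F1 in N,N-diethylaniline at about 160 °C should give 8 by aromatic Claisen rearrangement, 1,5-hydrogen shift and oxa-6π electrocyclisation.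

Step 9. Risks are competing oxidation of the phenolic chromene by the silver oxidant, over-oxidation of the newly formed bridge, and cycloaddition of the quinone methide onto the chromene double bond instead of conjugate addition. The fallback sets out from 13 and comes back at 15, and keeps the oxidant away from the chromene. Compound 13 would be dehydrogenated alone (Ag2O, TEMPO, MeOH/THF, 0 °C) so that the quinone methide is trapped by the solvent as the isolable ether (4R)-2-acetyl-4-[(2E)-3,7-dimethylocta-2,6-dien-1-yl]-3,5-dihydroxy-6-(methoxymethyl)-4-methylcyclohexa-2,5-dien-1-one F2. Warming F2 with 8 (NaOAc, toluene, 80 °C) should regenerate 14 by loss of methanol and give 15 by a non-oxidative Michael addition.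

Step 8. Risks are insufficient discrimination of the two enantiotopic faces of the reacting ring carbon (low enantioselectivity), a second allylation, and partial loss of the (E) geometry by syn/anti isomerisation of the allyl complex. The fallback sets out from 10 and 12 and comes back at 13. The geranylation would be run with the achiral zerovalent palladium catalyst Pd(PPh3)4 (THF, 25 °C) to give racemic 2-acetyl-4-[(2E)-3,7-dimethylocta-2,6-dien-1-yl]-3,5-dihydroxy-4,6-dimethylcyclohexa-2,5-dien-1-one F3. The enantiomers would then be separated by preparative chromatography on a polysaccharide-based chiral stationary phase to give 13.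

**Further compounds**
F1 | step 5 | 1-{2,6-dihydroxy-4-[(2-methylbut-3-yn-2-yl)oxy]phenyl}butan-1-one | CCCC(=O)c1c(O)cc(OC(C)(C)C#C)cc1O
F2 | step 9 | (4R)-2-acetyl-4-[(2E)-3,7-dimethylocta-2,6-dien-1-yl]-3,5-dihydroxy-6-(methoxymethyl)-4-methylcyclohexa-2,5-dien-1-one | COCC1=C(O)[C@@](C)(C/C=C(\C)CCC=C(C)C)C(O)=C(C(C)=O)C1=O
F3 | step 8 | racemic 2-acetyl-4-[(2E)-3,7-dimethylocta-2,6-dien-1-yl]-3,5-dihydroxy-4,6-dimethylcyclohexa-2,5-dien-1-one | CC1=C(O)C(C)(C/C=C(\C)CCC=C(C)C)C(O)=C(C(C)=O)C1=O
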